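**Plan**
- Retrosynthesis: cut the S–O bond of the C3 sulfate, then the C3–O bond (back to perbenzylated scutellarein), then the O1–C2 bond of ring C, redrawn as the isomeric O–C2 bond of a 5,7,8-trioxygenated flavone, and last the C8–O bond, which leads to apigenin.
- Enabling feature: in ring A both carbons ortho to C4a (C5 and C8a) carry oxygen, so ring C can open at O1–C2 and close again through the former O5; the C8 oxygen of the precursor thereby becomes the C6 oxygen of the target.
- Forward: apigenin already holds rings A, B and C; 7,4'-di-O-methylation, persulfate hydroxylation at C8, then hot HI (ether cleavage, ring C opened and re-closed to the 5,6,7 isomer), perbenzylation, C3 hydroxylation via the 2,3-epoxide, 3-O-sulfation, hydrogenolysis.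
- Stereochemistry: the target has no stereocentre; the two centres of the transient epoxide vanish on aromatisation.

Key step: step 3

Remark on the chemistry: the ring opening is run with hydrogen at C3, because flavonols and their 3-ethers are known to be demethylated by hot HI with the 5,7,8 pattern kept (the C3 oxygen makes C2 too electron-rich for hydration); the C3 oxygen is therefore added after the rearrangement.

Assumption: the target is drawn as the hydrogen sulfate; the sulfate is carried as its sodium salt and only protonated in the last operation, the free acid being kept cold and dry.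

**Step 1**
Reactants: 1 apigenin; 2 dimethyl sulfate
Product: 3 apigenin 7,4'-dimethyl ether (5-hydroxy-7-methoxy-2-(4-methoxyphenyl)chromen-4-one)
Conditions: Me2SO4 (2.2 equiv), K2CO3, acetone, reflux
Reagents that add atoms: dimethyl sulfate, COS(=O)(=O)OC
Why: Williamson O-methylation etherifies the acidic 7- and 4'-phenols, while the 5-OH, held in a hydrogen bond to the C4 carbonyl, stays free at this stoichiometry.

**Step 2**
Reactants: 3 apigenin 7,4'-dimethyl ether; 4 potassium persulfate
Product: 6 5,8-dihydroxy-7-methoxy-2-(4-methoxyphenyl)chromen-4-one, via Elbs sulfate ester 5 (not isolated)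
Conditions: K2S2O8 (1.2 equiv), aq. KOH, pyridine, 15–20 °C, 24 h; acidify to pH 5, remove unchanged 3; then conc. HCl, Na2SO3 (trace), 90 °C
Reagents that add atoms: potassium persulfate, [K+].[K+].[O-]S(=O)(=O)OOS(=O)(=O)[O-]
Why: Elbs persulfate oxidation, in which the 5-phenoxide is attacked by peroxydisulfate at its free para carbon C8 and the aryl sulfate 5 is then hydrolysed by acid with S–O cleavage to the quinol 6.

**Step 3**
Reactants: 6 5,8-dihydroxy-7-methoxy-2-(4-methoxyphenyl)chromen-4-one
Product: 9 scutellarein (5,6,7-trihydroxy-2-(4-hydroxyphenyl)chromen-4-one), via isoscutellarein 7 (not isolated), via ring-opened diketone 8 (not isolated)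
Conditions: 57% aq. HI, AcOH, reflux (ca. 125 °C), Ar; aq. NaHSO3 work-up
Reagents that add atoms: none
Why: HI cleaves both methyl ethers by SN2 attack of iodide at methyl to give 7, protonation of the pyranone carbonyl makes C2 electrophilic, and water adds there so that the O1–C2 bond breaks to the 1,3-diketone 8, whose aryl ring has hydroxyls on both carbons ortho to the acyl group. After rotation about the aryl–carbonyl bond the hydroxyl that was O5 attacks the protonated aroyl carbonyl (old C2) in a 6-exo-trig hemiketalisation, and loss of water restores the pyranone, so ring C is the only ring closed and O–C2 the only new skeletal bond. The closest known reaction is the Wessely–Moser rearrangement of 5,7,8-trioxygenated flavones to 5,6,7-trihydroxyflavones in hot HI or HBr. No stereocentre is formed. The selectivity needed is the direction of reclosure, and it is secured by reversibility, since every stage equilibrates in hot acid and the 5,6,7-trihydroxy isomer is the thermodynamic sink. The hydrogen at C3 keeps C2 electrophilic enough for hydration, and the diketone has no leaving group that would allow contraction to an aurone.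

**Step 4**
Reactants: 9 scutellarein; 10 benzyl bromide
Product: 11 5,6,7-tris(benzyloxy)-2-[4-(benzyloxy)phenyl]chromen-4-one
Conditions: BnBr (6 equiv), K2CO3, KI (cat.), DMF, 70 °C, Ar
Reagents that add atoms: benzyl bromide, BrCc1ccccc1
Why: Williamson etherification, in which the three unchelated phenols react readily and the hydrogen-bonded 5-OH follows with excess bromide, iodide catalysis and heat, while exclusion of air protects the pyrogallol-type ring A from oxidation in base.

**Step 5**
Reactants: 11 5,6,7-tris(benzyloxy)-2-[4-(benzyloxy)phenyl]chromen-4-one; 12 dimethyldioxirane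
Product: 14 5,6,7-tris(benzyloxy)-2-[4-(benzyloxy)phenyl]-3-hydroxychromen-4-one, via flavone epoxide 13 (not isolated)
Conditions: DMDO (acetone solution, 3 equiv, made from KHSO5/acetone/NaHCO3), CH2Cl2, 0 °C → rt; then TsOH·H2O (cat.), CH2Cl2, rt
Reagents that add atoms: dimethyldioxirane, CC1(C)OO1
Why: Dimethyldioxirane epoxidation of the C2=C3 bond of a fully O-protected flavone, followed by acid-catalysed opening of the epoxide at C2 (cation stabilised by O1 and the aryl group) and loss of H3, gives the flavonol, so the two stereocentres of the racemic, necessarily cis-fused 13 are erased.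

**Step 6**
Reactants: 14 5,6,7-tris(benzyloxy)-2-[4-(benzyloxy)phenyl]-3-hydroxychromen-4-one; 15 sulfur trioxide–pyridine complex
Product: 17 sodium 5,6,7-tris(benzyloxy)-2-[4-(benzyloxy)phenyl]-4-oxochromen-3-yl sulfate, via pyridinium sulfate 16 (not isolated)
Conditions: SO3·pyridine (5 equiv), pyridine, 60 °C; then aq. NaHCO3, reversed-phase (C18) isolation
Reagents that add atoms: sulfur trioxide–pyridine complex, [O-]S(=O)(=O)[n+]1ccccc1; sodium hydrogen carbonate, [Na+].OC([O-])=O
Why: O-Sulfonation of the only free hydroxyl by an SO3–amine complex is the standard way from benzyl-protected flavonols to their 3-sulfates, and exchange to the sodium salt removes pyridine, which would slow the hydrogenolysis that follows.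

**Step 7**
Reactants: 17 sodium 5,6,7-tris(benzyloxy)-2-[4-(benzyloxy)phenyl]-4-oxochromen-3-yl sulfate
Product: 19 6-hydroxykaempferol 3-sulfate (5,6,7-trihydroxy-2-(4-hydroxyphenyl)-4-oxochromen-3-yl hydrogen sulfate), via sodium salt 18 (not isolated)
Conditions: H2 (1 atm), 10% Pd/C, THF/MeOH, rt; filter under Ar; then aq. HCl (1.0 equiv), 0 °C, C18 desalting, freeze-drying
Reagents that add atoms: none
Why: Catalytic hydrogenolysis cleaves the four aryl benzyl ethers under neutral conditions that leave the sulfate monoester anion and the chromenone double bond alone, and cold stoichiometric acid then only protonates the salt.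

**Compound list**
1 | apigenin (5,7-dihydroxy-2-(4-hydroxyphenyl)chromen-4-one) | O=c1cc(-c2ccc(O)cc2)oc2cc(O)cc(O)c12 | starting material
2 | dimethyl sulfate | COS(=O)(=O)OC | starting material
3 | apigenin 7,4'-dimethyl ether (5-hydroxy-7-methoxy-2-(4-methoxyphenyl)chromen-4-one) | COc1ccc(-c2cc(=O)c3c(O)cc(OC)cc3o2)cc1 | intermediate
4 | potassium persulfate | [K+].[K+].[O-]S(=O)(=O)OOS(=O)(=O)[O-] | starting material
5 | potassium 5-hydroxy-7-methoxy-2-(4-methoxyphenyl)-4-oxochromen-8-yl sulfate | COc1ccc(-c2cc(=O)c3c(O)cc(OC)c(OS(=O)(=O)[O-])c3o2)cc1.[K+] | intermediate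
6 | 5,8-dihydroxy-7-methoxy-2-(4-methoxyphenyl)chromen-4-one | COc1ccc(-c2cc(=O)c3c(O)cc(OC)c(O)c3o2)cc1 | intermediate
7 | isoscutellarein (5,7,8-trihydroxy-2-(4-hydroxyphenyl)chromen-4-one) | O=c1cc(-c2ccc(O)cc2)oc2c(O)c(O)cc(O)c12 | intermediate
8 | 1-(4-hydroxyphenyl)-3-(2,3,4,6-tetrahydroxyphenyl)propane-1,3-dione | O=C(CC(=O)c1c(O)cc(O)c(O)c1O)c1ccc(O)cc1 | intermediate
9 | scutellarein (5,6,7-trihydroxy-2-(4-hydroxyphenyl)chromen-4-one) | O=c1cc(-c2ccc(O)cc2)oc2cc(O)c(O)c(O)c12 | intermediate
10 | benzyl bromide | BrCc1ccccc1 | starting material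
11 | 5,6,7-tris(benzyloxy)-2-[4-(benzyloxy)phenyl]chromen-4-one | O=c1cc(-c2ccc(OCc3ccccc3)cc2)oc2cc(OCc3ccccc3)c(OCc3ccccc3)c(OCc3ccccc3)c12 | intermediate
12 | dimethyldioxirane (reagent, made from acetone and KHSO5 just before use) | CC1(C)OO1 | starting material
13 | racemic 5,6,7-tris(benzyloxy)-2-[4-(benzyloxy)phenyl]-2,3-epoxychroman-4-one (oxirane cis-fused to ring C, one enantiomer drawn) | O=C1[C@@H]2O[C@]2(c2ccc(OCc3ccccc3)cc2)Oc2cc(OCc3ccccc3)c(OCc3ccccc3)c(OCc3ccccc3)c21 | intermediate
14 | 5,6,7-tris(benzyloxy)-2-[4-(benzyloxy)phenyl]-3-hydroxychromen-4-one | O=c1c(O)c(-c2ccc(OCc3ccccc3)cc2)oc2cc(OCc3ccccc3)c(OCc3ccccc3)c(OCc3ccccc3)c12 | intermediate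
15 | sulfur trioxide–pyridine complex | [O-]S(=O)(=O)[n+]1ccccc1 | starting material
16 | pyridinium 5,6,7-tris(benzyloxy)-2-[4-(benzyloxy)phenyl]-4-oxochromen-3-yl sulfate | O=c1c(OS(=O)(=O)[O-])c(-c2ccc(OCc3ccccc3)cc2)oc2cc(OCc3ccccc3)c(OCc3ccccc3)c(OCc3ccccc3)c12.c1cc[nH+]cc1 | intermediate
17 | sodium 5,6,7-tris(benzyloxy)-2-[4-(benzyloxy)phenyl]-4-oxochromen-3-yl sulfate | O=c1c(OS(=O)(=O)[O-])c(-c2ccc(OCc3ccccc3)cc2)oc2cc(OCc3ccccc3)c(OCc3ccccc3)c(OCc3ccccc3)c12.[Na+] | intermediate
18 | sodium 5,6,7-trihydroxy-2-(4-hydroxyphenyl)-4-oxochromen-3-yl sulfate | O=c1c(OS(=O)(=O)[O-])c(-c2ccc(O)cc2)oc2cc(O)c(O)c(O)c12.[Na+] | intermediate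
19 | 6-hydroxykaempferol 3-sulfate (5,6,7-trihydroxy-2-(4-hydroxyphenyl)-4-oxochromen-3-yl hydrogen sulfate) | O=c1c(OS(=O)(=O)O)c(-c2ccc(O)cc2)oc2cc(O)c(O)c(O)c12 | target

Total step count: 7. Longest linear sequence: 7 steps (from apigenin 1).

**Steps most likely to fail**

Step 2: the Elbs oxidation may stop at low conversion, and the electron-rich phenoxide and quinol may be over-oxidised to dark polymeric material in alkaline persulfate. The fallback sets out from apigenin 1 and comes back to the route at 7. Duff formylation of 1 (hexamethylenetetramine, AcOH, 100 °C, then aq. HCl) should give 8-formylapigenin F1. Dakin oxidation of F1 (H2O2, aq. NaOH, 0 °C, Ar, then acidification) should give isoscutellarein 7, this time isolated. Heating 7 in the acid of step 3, where no ether cleavage is needed, then leads to 9. Formylation at the other free carbon of ring A would do no harm, because the acid equilibration funnels both oxygenation patterns to 9.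

Step 5: the dioxirane may attack benzylic C–H bonds or the electron-rich ring A faster than the hindered, electron-poor enone, and the epoxide may open along other paths than to the flavonol. The fallback sets out from 11 and comes back at 14. Deprotonation at C3 with LDA (THF, −78 °C) should give the 3-lithioflavone F2. Trapping with B(OMe)3 should give the dimethyl boronate F3. Oxidation in the same flask with H2O2/AcOH (0 °C → rt) should give 14 by carbon-to-oxygen migration from boron; this is an anionic C3 functionalisation in place of the epoxidation.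

Step 3: ether cleavage may outrun ring opening, so that the 5,7,8 and 5,6,7 isomers are formed together and are hard to separate, or the polyphenol may decompose on the long heating needed for full equilibration. The fallback sets out from 3 and comes back at 9, and it puts the C6 oxygen in directly with no ring opening. Iodination ortho to the free 5-OH (I2, TlOAc, CH2Cl2, rt; the phenoxide of monovalent thallium directs to C6) should give 5-hydroxy-6-iodo-7-methoxy-2-(4-methoxyphenyl)chromen-4-one F4. Ullmann-type methoxylation (NaOMe, CuBr, DMF/MeOH, 110 °C) should give 5-hydroxy-6,7-dimethoxy-2-(4-methoxyphenyl)chromen-4-one F5. BBr3 (CH2Cl2, −78 °C → rt) should then cleave the three methyl ethers to 9.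

**Further compounds**
F1 | step 2 | 8-formylapigenin (5,7-dihydroxy-2-(4-hydroxyphenyl)-4-oxochromene-8-carbaldehyde) | O=Cc1c(O)cc(O)c2c(=O)cc(-c3ccc(O)cc3)oc12
F2 | step 5 | 5,6,7-tris(benzyloxy)-2-[4-(benzyloxy)phenyl]-3-lithiochromen-4-one | [Li]c1c(-c2ccc(OCc3ccccc3)cc2)oc2cc(OCc3ccccc3)c(OCc3ccccc3)c(OCc3ccccc3)c2c1=O
F3 | step 5 | dimethyl {5,6,7-tris(benzyloxy)-2-[4-(benzyloxy)phenyl]-4-oxochromen-3-yl}boronate | COB(OC)c1c(-c2ccc(OCc3ccccc3)cc2)oc2cc(OCc3ccccc3)c(OCc3ccccc3)c(OCc3ccccc3)c2c1=O
F4 | step 3 | 5-hydroxy-6-iodo-7-methoxy-2-(4-methoxyphenyl)chromen-4-one | COc1ccc(-c2cc(=O)c3c(O)c(I)c(OC)cc3o2)cc1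
F5 | step 3 | 5-hydroxy-6,7-dimethoxy-2-(4-methoxyphenyl)chromen-4-one | COc1ccc(-c2cc(=O)c3c(O)c(OC)c(OC)cc3o2)cc1
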